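**Plan**

- Retrosynthesis: the seventeen O–H bonds go back to methyl ethers. The D–O–E diaryl ether is cut next (ring D phenol + trimer EFG bromide). Ring D is then taken apart into dimethyl squarate and a 1-aryloxyvinyl anion that already carries rings A–C. The five remaining diaryl ethers are phenol/aryl bromide unions.
- Enabling feature: ring D (C1 bears the oxygen to ring C, C2 is the only CH, C3–C5 carry OH, C6 bears the oxygen to ring E) has five contiguous oxygenated carbons. C3–C6 with their four oxygens map onto squarate; C1 and C2 map onto a 1-aryloxyvinyl unit in which the C–O–D ether already exists.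
- Forward: A + B, then C (brought in as a bromoaryl dichlorovinyl ether) by Ullmann couplings. The dichlorovinyl ether becomes the ethynyl ether, the 1-stannylvinyl ether and then the vinyllithium, which adds to dimethyl squarate and is silylated. Thermolysis closes ring D through the C2–C3 bond.
- The new C3 phenol is methylated, the C6 silyl ether is cleaved, and the freed oxygen is coupled with trimer EFG bromide (two Ullmann couplings, then sterically controlled C–H borylation/bromination). BBr3 then frees all hydroxyls.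
- Stereochemistry: the target is achiral. The single stereocentre of the route (C4 of the cyclobutenone) is made racemic and vanishes on aromatisation. The only selectivity needed is outward rotation of the silyloxy group in the ring opening.

Key step: step 9

Remark on the chemistry: in every diaryl ether of the target the oxygen sits on the di-ortho-oxygenated carbon of the ring nearer to A and on an ortho-unsubstituted carbon of the next ring. Every coupling therefore pairs a hindered phenol with an unhindered aryl bromide.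
Notation: ArO = 4-[3,5-dimethoxy-4-(2,4,6-trimethoxyphenoxy)phenoxy]-2,6-dimethoxyphenoxy, the permethylated trimer ABC aryloxy group.

**Route**

Step 1
Reactants: 1 4-bromo-2,6-dimethoxyphenol
Product: 2 2-(benzyloxy)-5-bromo-1,3-dimethoxybenzene
Conditions: BnBr, K2CO3, DMF, rt
Reagents that add atoms: benzyl bromide, BrCc1ccccc1
Why: Williamson etherification masks the hindered phenol oxygen of the future rings B and F as a benzyl ether that survives copper catalysis and is removed later by hydrogenolysis.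

Step 2
Reactants: 3 2,4,6-trimethoxyphenol; 2 2-(benzyloxy)-5-bromo-1,3-dimethoxybenzene
Product: 4 dimer AB benzyl ether 2-[4-(benzyloxy)-3,5-dimethoxyphenoxy]-1,3,5-trimethoxybenzene
Conditions: CuI (10 mol %), picolinic acid (20 mol %), K3PO4, DMSO, 90 °C, argon
Reagents that add atoms: none
Why: Ullmann-type diaryl ether synthesis under monovalent copper/picolinic acid catalysis, a ligand system suited to di-ortho-substituted phenols and electron-rich aryl bromides, joins the ring A oxygen to the ortho-unsubstituted C–Br carbon of ring B.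

Step 3
Reactants: 4 dimer AB benzyl ether
Product: 5 dimer AB phenol 2,6-dimethoxy-4-(2,4,6-trimethoxyphenoxy)phenol
Conditions: H2 (1 atm), 10% Pd/C, EtOAc/MeOH, rt
Reagents that add atoms: none
Why: Catalytic hydrogenolysis cleaves only the benzylic C–O bond and leaves methyl and diaryl ethers untouched.

Step 4
Reactants: 1 4-bromo-2,6-dimethoxyphenol
Product: 6 5-bromo-2-[(E)-1,2-dichloroethenoxy]-1,3-dimethoxybenzene
Conditions: Cl2C=CHCl, K2CO3, DMF, 70 °C
Reagents that add atoms: trichloroethylene, ClC=C(Cl)Cl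
Why: Anti addition of the phenoxide to dichloroacetylene formed in situ from trichloroethylene (the standard dichlorovinyl ether synthesis) protects the ring C oxygen with a group that is also the latent 1-aryloxyvinyl anion, and the aryl bromide is inert to it.

Step 5
Reactants: 5 dimer AB phenol; 6 5-bromo-2-[(E)-1,2-dichloroethenoxy]-1,3-dimethoxybenzene
Product: 7 trimer ABC dichlorovinyl ether 2-{4-[4-((E)-1,2-dichloroethenoxy)-3,5-dimethoxyphenoxy]-3,5-dimethoxyphenoxy}-1,3,5-trimethoxybenzene
Conditions: CuI (10 mol %), picolinic acid (20 mol %), K3PO4, DMSO, 90 °C, argon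
Reagents that add atoms: none
Why: Ullmann-type coupling as in step 2, in which the aryl C–Br bond should react with the copper phenoxide far faster than the vinylic C–Cl bonds of a group that is itself made under carbonate in hot DMF.

Step 6
Reactants: 7 trimer ABC dichlorovinyl ether
Product: 10 trimer ABC ethynyl ether 2-{4-[4-(ethynyloxy)-3,5-dimethoxyphenoxy]-3,5-dimethoxyphenoxy}-1,3,5-trimethoxybenzene, via chloroethynyl ether 8 (not isolated), via lithium acetylide 9 (not isolated)
Conditions: n-BuLi (2.5 equiv), THF, −78 to −40 °C; then MeOH, −78 °C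
Reagents that add atoms: none
Why: In the standard ynol ether synthesis from dichlorovinyl ethers, deprotonation and loss of chloride give the chloroalkyne, chlorine–lithium exchange gives the acetylide and methanol protonates it, and any ring lithiation by excess base is reversed by the same protic quench.

Step 7
Reactants: 10 trimer ABC ethynyl ether
Product: 11 tributyl[1-(ArO)ethenyl]stannane
Conditions: Bu3SnH (slow addition), Pd(PPh3)4 (2 mol %), THF, 0 °C
Reagents that add atoms: tributyltin hydride, CCCC[SnH](CCCC)CCCC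
Why: Hydrostannation of a 1-oxyalkyne under zerovalent palladium catalysis is a syn addition that places tin on the oxygen-bearing carbon and hydrogen on the terminal carbon, giving the α-stannyl enol ether.

Step 8
Reactants: 11 tributyl[1-(ArO)ethenyl]stannane; 12 dimethyl squarate
Product: 15 racemic 4-[1-(ArO)ethenyl]-4-(tert-butyldimethylsilyloxy)-2,3-dimethoxycyclobut-2-en-1-one, via vinyllithium 13 (not isolated), via lithium alkoxide 14 (not isolated)
Conditions: n-BuLi (1.05 equiv), THF, −78 °C; then 12, THF, −78 °C; then TBSOTf, −78 to −20 °C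
Reagents that add atoms: tert-butyldimethylsilyl trifluoromethanesulfonate, CC(C)(C)[Si](C)(C)OS(=O)(=O)C(F)(F)F
Why: Tin–lithium exchange gives the 1-aryloxyvinyllithium regiospecifically (direct deprotonation of the vinyl ether would compete with ortho-lithiation at six ring C–H positions flanked by two oxygens); it adds 1,2 to one carbonyl of dimethyl squarate, the alkoxide is silylated in situ, and the quaternary stereocentre forms as a racemate because nothing chiral is present.

Step 9
Reactants: 15 racemic 4-[1-(ArO)ethenyl]-4-(tert-butyldimethylsilyloxy)-2,3-dimethoxycyclobut-2-en-1-one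
Product: 18 tetramer ABCD phenol 4-(tert-butyldimethylsilyloxy)-2,3-dimethoxy-5-(ArO)phenol, via dienylketene 16 (not isolated), via cyclohexadienone 17 (not isolated)
Conditions: toluene (0.02 M), 110 °C, argon
Reagents that add atoms: none
Why: This is a Moore rearrangement of a 4-alkenyl-4-oxycyclobutenone: conrotatory 4π electrocyclic opening of the bond between the carbonyl carbon and the quaternary carbon gives the (Z)-dienylketene 16, whose ketene carbon bonds to the vinyl CH2 carbon in a thermal disrotatory 6π electrocyclisation that closes the six-membered ring D, and cyclohexa-2,4-dienone 17 then tautomerises to the phenol. The closest known reaction type is the ring expansion of squarate adducts of 1-alkoxyvinyl and cyclic enol ether lithium reagents to alkoxy hydroquinone derivatives. The squarate carbons become C3–C6 of ring D with their four oxygens, and the vinyl ether supplies C1 with the finished C–O–D ether and C2 as the only CH, so the substitution pattern is fixed by construction. The step needs the vinyl group to turn inward, cis to the ketene, during ring opening; the silyloxy donor on the sp3 carbon rotates outward by the normal torquoselectivity of oxygen donors, which secures this. No stereocentre is created, since the racemic quaternary carbon becomes aromatic C6. The two new ring oxygens come out differentiated, free OH at C3 and silyl ether at C6.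

Step 10
Reactants: 18 tetramer ABCD phenol
Product: 19 tert-butyl[2,3,4-trimethoxy-6-(ArO)phenoxy]dimethylsilane
Conditions: MeI, K2CO3, acetone, 40 °C
Reagents that add atoms: iodomethane, CI
Why: Williamson methylation of the unhindered C3 phenol gives it the same protection as all other hydroxyls, while the hindered aryl silyl ether should survive K2CO3 in dry acetone.

Step 11
Reactants: 19 tert-butyl[2,3,4-trimethoxy-6-(ArO)phenoxy]dimethylsilane
Product: 20 tetramer ABCD phenol 2,3,4-trimethoxy-6-(ArO)phenol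
Conditions: Bu4NF, AcOH, THF, 0 °C
Reagents that add atoms: none
Why: Fluoride-induced cleavage of the aryl silyl ether frees the C6 oxygen of ring D, and the acetic acid buffer keeps the electron-rich phenol out of its oxidation-prone phenoxide form.

Step 12
Reactants: 21 2,6-dimethoxyphenol; 2 2-(benzyloxy)-5-bromo-1,3-dimethoxybenzene
Product: 22 2-(benzyloxy)-5-(2,6-dimethoxyphenoxy)-1,3-dimethoxybenzene
Conditions: CuI (10 mol %), picolinic acid (20 mol %), K3PO4, DMSO, 90 °C, argon
Reagents that add atoms: none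
Why: Ullmann-type coupling as in step 2 joins the ring E oxygen to the ortho-unsubstituted C–Br carbon of the ring F building block.

Step 13
Reactants: 22 2-(benzyloxy)-5-(2,6-dimethoxyphenoxy)-1,3-dimethoxybenzene
Product: 23 4-(2,6-dimethoxyphenoxy)-2,6-dimethoxyphenol
Conditions: H2 (1 atm), 10% Pd/C, EtOAc/MeOH, rt
Reagents that add atoms: none
Why: Catalytic hydrogenolysis of the benzyl ether frees the ring F phenol without touching the other ethers.

Step 14
Reactants: 23 4-(2,6-dimethoxyphenoxy)-2,6-dimethoxyphenol; 24 5-bromo-1,2,3-trimethoxybenzene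
Product: 25 trimer EFG 2-[3,5-dimethoxy-4-(3,4,5-trimethoxyphenoxy)phenoxy]-1,3-dimethoxybenzene
Conditions: CuI (10 mol %), picolinic acid (20 mol %), K3PO4, DMSO, 90 °C, argon
Reagents that add atoms: none
Why: Ullmann-type coupling as in step 2 attaches ring G to the hindered ring F oxygen.

Step 15
Reactants: 25 trimer EFG
Product: 27 trimer EFG bromide 5-bromo-2-[3,5-dimethoxy-4-(3,4,5-trimethoxyphenoxy)phenoxy]-1,3-dimethoxybenzene, via pinacol boronate 26 (not isolated)
Conditions: [Ir(cod)OMe]2 (1.5 mol %), 4,4'-di-tert-butyl-2,2'-bipyridine (3 mol %), B2pin2, THF, 80 °C; then CuBr2 (3 equiv), MeOH/H2O (1:1), 80 °C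
Reagents that add atoms: copper dibromide CuBr2, [Cu+2].[Br-].[Br-]
Why: Iridium-catalysed C–H borylation is sterically controlled and should attack only the ring E hydrogen para to the ether oxygen, the single C–H of 25 with no ortho substituent, and one-pot copper-mediated bromodeboronation then replaces boron by bromine at that carbon without free electrophilic bromine.

Step 16
Reactants: 20 tetramer ABCD phenol; 27 trimer EFG bromide
Product: 28 heptadeca-O-methyl heptamer ABCDEFG
Conditions: CuI (30 mol %), picolinic acid (60 mol %), K3PO4, DMSO, 110 °C, argon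
Reagents that add atoms: none
Why: Ullmann-type coupling of the ring D phenol with the ortho-unsubstituted aryl bromide of ring E, run at higher copper loading and temperature because this phenoxide is flanked by an aryloxy and a methoxy group.

Step 17
Reactants: 28 heptadeca-O-methyl heptamer ABCDEFG
Product: 29 CNP0304148.0
Conditions: BBr3 (40 equiv), CH2Cl2, −78 °C to rt; then H2O, 0 °C; handled under argon
Reagents that add atoms: none
Why: Lewis acid ether cleavage by BBr3 removes all seventeen methyl groups through bromide attack at the methyl carbon, whereas diaryl ether C–O bonds offer no sp3 carbon and should stay intact.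

**Compound list**

1 | 4-bromo-2,6-dimethoxyphenol | COc1cc(Br)cc(OC)c1O | starting material
2 | 2-(benzyloxy)-5-bromo-1,3-dimethoxybenzene | COc1cc(Br)cc(OC)c1OCc1ccccc1 | intermediate
3 | 2,4,6-trimethoxyphenol | COc1cc(OC)c(O)c(OC)c1 | starting material
4 | dimer AB benzyl ether, 2-[4-(benzyloxy)-3,5-dimethoxyphenoxy]-1,3,5-trimethoxybenzene | COc1cc(OC)c(Oc2cc(OC)c(OCc3ccccc3)c(OC)c2)c(OC)c1 | intermediate
5 | dimer AB phenol, 2,6-dimethoxy-4-(2,4,6-trimethoxyphenoxy)phenol | COc1cc(OC)c(Oc2cc(OC)c(O)c(OC)c2)c(OC)c1 | intermediate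
6 | 5-bromo-2-[(E)-1,2-dichloroethenoxy]-1,3-dimethoxybenzene | COc1cc(Br)cc(OC)c1O/C(Cl)=C\Cl | intermediate
7 | trimer ABC (E)-1,2-dichlorovinyl ether, 2-{4-[4-((E)-1,2-dichloroethenoxy)-3,5-dimethoxyphenoxy]-3,5-dimethoxyphenoxy}-1,3,5-trimethoxybenzene | COc1cc(OC)c(Oc2cc(OC)c(Oc3cc(OC)c(O/C(Cl)=C\Cl)c(OC)c3)c(OC)c2)c(OC)c1 | intermediate
8 | trimer ABC chloroethynyl ether (ArO–C≡C–Cl) | COc1cc(OC)c(Oc2cc(OC)c(Oc3cc(OC)c(OC#CCl)c(OC)c3)c(OC)c2)c(OC)c1 | intermediate
9 | lithium acetylide of the trimer ABC ethynyl ether (ArO–C≡C–Li) | COc1cc(OC)c(Oc2cc(OC)c(Oc3cc(OC)c(OC#C[Li])c(OC)c3)c(OC)c2)c(OC)c1 | intermediate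
10 | trimer ABC ethynyl ether, 2-{4-[4-(ethynyloxy)-3,5-dimethoxyphenoxy]-3,5-dimethoxyphenoxy}-1,3,5-trimethoxybenzene | COc1cc(OC)c(Oc2cc(OC)c(Oc3cc(OC)c(OC#C)c(OC)c3)c(OC)c2)c(OC)c1 | intermediate
11 | tributyl[1-(ArO)ethenyl]stannane | COc1cc(OC)c(Oc2cc(OC)c(Oc3cc(OC)c(OC(=C)[Sn](CCCC)(CCCC)CCCC)c(OC)c3)c(OC)c2)c(OC)c1 | intermediate
12 | dimethyl squarate, 3,4-dimethoxycyclobut-3-ene-1,2-dione | COC1=C(OC)C(=O)C1=O | starting material
13 | 1-(ArO)ethenyllithium | COc1cc(OC)c(Oc2cc(OC)c(Oc3cc(OC)c(OC(=C)[Li])c(OC)c3)c(OC)c2)c(OC)c1 | intermediate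
14 | lithium alkoxide of racemic 4-[1-(ArO)ethenyl]-4-hydroxy-2,3-dimethoxycyclobut-2-en-1-one | COc1cc(OC)c(Oc2cc(OC)c(Oc3cc(OC)c(OC(=C)C4(O[Li])C(OC)=C(OC)C4=O)c(OC)c3)c(OC)c2)c(OC)c1 | intermediate
15 | racemic 4-[1-(ArO)ethenyl]-4-(tert-butyldimethylsilyloxy)-2,3-dimethoxycyclobut-2-en-1-one | COc1cc(OC)c(Oc2cc(OC)c(Oc3cc(OC)c(OC(=C)C4(O[Si](C)(C)C(C)(C)C)C(OC)=C(OC)C4=O)c(OC)c3)c(OC)c2)c(OC)c1 | intermediate
16 | (Z)-dienylketene, (3Z)-5-(ArO)-4-(tert-butyldimethylsilyloxy)-2,3-dimethoxyhexa-1,3,5-trien-1-one | COc1cc(OC)c(Oc2cc(OC)c(Oc3cc(OC)c(OC(=C)/C(O[Si](C)(C)C(C)(C)C)=C(OC)\C(OC)=C=O)c(OC)c3)c(OC)c2)c(OC)c1 | intermediate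
17 | 5-(ArO)-4-(tert-butyldimethylsilyloxy)-2,3-dimethoxycyclohexa-2,4-dien-1-one | COc1cc(OC)c(Oc2cc(OC)c(Oc3cc(OC)c(OC4=C(O[Si](C)(C)C(C)(C)C)C(OC)=C(OC)C(=O)C4)c(OC)c3)c(OC)c2)c(OC)c1 | intermediate
18 | tetramer ABCD phenol, 4-(tert-butyldimethylsilyloxy)-2,3-dimethoxy-5-(ArO)phenol | COc1cc(OC)c(Oc2cc(OC)c(Oc3cc(OC)c(Oc4cc(O)c(OC)c(OC)c4O[Si](C)(C)C(C)(C)C)c(OC)c3)c(OC)c2)c(OC)c1 | intermediate
19 | tert-butyl[2,3,4-trimethoxy-6-(ArO)phenoxy]dimethylsilane | COc1cc(OC)c(Oc2cc(OC)c(Oc3cc(OC)c(Oc4cc(OC)c(OC)c(OC)c4O[Si](C)(C)C(C)(C)C)c(OC)c3)c(OC)c2)c(OC)c1 | intermediate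
20 | tetramer ABCD phenol, 2,3,4-trimethoxy-6-(ArO)phenol | COc1cc(OC)c(Oc2cc(OC)c(Oc3cc(OC)c(Oc4cc(OC)c(OC)c(OC)c4O)c(OC)c3)c(OC)c2)c(OC)c1 | intermediate
21 | 2,6-dimethoxyphenol | COc1cccc(OC)c1O | starting material
22 | 2-(benzyloxy)-5-(2,6-dimethoxyphenoxy)-1,3-dimethoxybenzene | COc1cccc(OC)c1Oc1cc(OC)c(OCc2ccccc2)c(OC)c1 | intermediate
23 | 4-(2,6-dimethoxyphenoxy)-2,6-dimethoxyphenol | COc1cccc(OC)c1Oc1cc(OC)c(O)c(OC)c1 | intermediate
24 | 5-bromo-1,2,3-trimethoxybenzene | COc1cc(Br)cc(OC)c1OC | starting material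
25 | trimer EFG, 2-[3,5-dimethoxy-4-(3,4,5-trimethoxyphenoxy)phenoxy]-1,3-dimethoxybenzene | COc1cccc(OC)c1Oc1cc(OC)c(Oc2cc(OC)c(OC)c(OC)c2)c(OC)c1 | intermediate
26 | trimer EFG pinacol boronate, 2-{4-[3,5-dimethoxy-4-(3,4,5-trimethoxyphenoxy)phenoxy]-3,5-dimethoxyphenyl}-4,4,5,5-tetramethyl-1,3,2-dioxaborolane | COc1cc(B2OC(C)(C)C(C)(C)O2)cc(OC)c1Oc1cc(OC)c(Oc2cc(OC)c(OC)c(OC)c2)c(OC)c1 | intermediate
27 | trimer EFG bromide, 5-bromo-2-[3,5-dimethoxy-4-(3,4,5-trimethoxyphenoxy)phenoxy]-1,3-dimethoxybenzene | COc1cc(Br)cc(OC)c1Oc1cc(OC)c(Oc2cc(OC)c(OC)c(OC)c2)c(OC)c1 | intermediate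
28 | heptadeca-O-methyl heptamer ABCDEFG | COc1cc(OC)c(Oc2cc(OC)c(Oc3cc(OC)c(Oc4cc(OC)c(OC)c(OC)c4Oc4cc(OC)c(Oc5cc(OC)c(Oc6cc(OC)c(OC)c(OC)c6)c(OC)c5)c(OC)c4)c(OC)c3)c(OC)c2)c(OC)c1 | intermediate
29 | CNP0304148.0 | Oc1cc(O)c(Oc2cc(O)c(Oc3cc(O)c(Oc4cc(O)c(O)c(O)c4Oc4cc(O)c(Oc5cc(O)c(Oc6cc(O)c(O)c(O)c6)c(O)c5)c(O)c4)c(O)c3)c(O)c2)c(O)c1 | target

**Count and risks**

Total step count: 17. Longest linear sequence: 12 steps (steps 1, 2, 3, 5, 6, 7, 8, 9, 10, 11, 16, 17).

Step 16 is the most likely to fail. Carbon–oxygen bond formation at a phenoxide flanked by an aryloxy and a methoxy group may be slow, so that reductive loss of bromine from 27 and oxidative decay of the electron-rich phenoxide take over. The fallback sets out from 20 and avoids copper at this oxygen. Nucleophilic aromatic substitution of 20 on 4-fluoro-2,6-dimethoxybenzaldehyde (K2CO3, DMSO, 110 °C), activated by the para aldehyde, should give the pentamer ABCDE aldehyde F1. Baeyer–Villiger (Dakin-type) oxidation with mCPBA in CH2Cl2 would give the pentamer ABCDE aryl formate F2, which is methanolysed in the same flask (K2CO3, MeOH) to the pentamer ABCDE phenol F3. This ordinary 2,6-dimethoxyphenol is coupled with 2 under the conditions of step 12 to the hexamer ABCDEF benzyl ether F4, hydrogenolysed as in step 13 to the hexamer ABCDEF phenol F5, and coupled with 24 as in step 14 to come back to the route at 28.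

Step 15 is the second risk. Oxidative or electrophilic bromination of the very electron-rich rings F and G by CuBr2 may compete with substitution at boron, and borylation may stall on the crowded substrate. The fallback sets out from 1 and carries the bromine from the start. Coupling of 1 with commercial 5-iodo-1,2,3-trimethoxybenzene (CuI, picolinic acid, K3PO4, DMSO, 80 °C), in which the aryl iodide should react much faster than the bromide on the phenoxide ring, gives the dimer FG bromide F6. Aromatic Finkelstein exchange (CuI, trans-N,N'-dimethylcyclohexane-1,2-diamine, NaI, dioxane, 110 °C) gives the dimer FG iodide F7. A second iodide-selective coupling of F7 with 1 comes back to the route at 27.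

Step 7 is the third risk. Tin may be delivered to the terminal carbon, the terminal ynol ether may polymerise before it is hydrostannated, and the α-stannyl enol ether may lose tin by protonation on silica. The fallback sets out from 10 and is tin-free. Markovnikov addition of HBr (Me3SiBr/MeOH, CH2Cl2, −40 °C), whose regiochemistry is fixed by protonation at the terminal carbon of the ynol ether, gives the trimer ABC 1-bromovinyl ether F8. Bromine–lithium exchange (t-BuLi, 2 equiv, THF, −78 °C) gives vinyllithium 13, which is carried through the rest of step 8 to come back to the route at 15.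

**Further compounds**

F1 | step 16 | pentamer ABCDE aldehyde, 4-[2,3,4-trimethoxy-6-(ArO)phenoxy]-2,6-dimethoxybenzaldehyde | COc1cc(OC)c(Oc2cc(OC)c(Oc3cc(OC)c(Oc4cc(OC)c(OC)c(OC)c4Oc4cc(OC)c(C=O)c(OC)c4)c(OC)c3)c(OC)c2)c(OC)c1
F2 | step 16 | pentamer ABCDE aryl formate, 4-[2,3,4-trimethoxy-6-(ArO)phenoxy]-2,6-dimethoxyphenyl formate | COc1cc(OC)c(Oc2cc(OC)c(Oc3cc(OC)c(Oc4cc(OC)c(OC)c(OC)c4Oc4cc(OC)c(OC=O)c(OC)c4)c(OC)c3)c(OC)c2)c(OC)c1
F3 | step 16 | pentamer ABCDE phenol, 4-[2,3,4-trimethoxy-6-(ArO)phenoxy]-2,6-dimethoxyphenol | COc1cc(OC)c(Oc2cc(OC)c(Oc3cc(OC)c(Oc4cc(OC)c(OC)c(OC)c4Oc4cc(OC)c(O)c(OC)c4)c(OC)c3)c(OC)c2)c(OC)c1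
F4 | step 16 | hexamer ABCDEF benzyl ether | COc1cc(OC)c(Oc2cc(OC)c(Oc3cc(OC)c(Oc4cc(OC)c(OC)c(OC)c4Oc4cc(OC)c(Oc5cc(OC)c(OCc6ccccc6)c(OC)c5)c(OC)c4)c(OC)c3)c(OC)c2)c(OC)c1
F5 | step 16 | hexamer ABCDEF phenol | COc1cc(OC)c(Oc2cc(OC)c(Oc3cc(OC)c(Oc4cc(OC)c(OC)c(OC)c4Oc4cc(OC)c(Oc5cc(OC)c(O)c(OC)c5)c(OC)c4)c(OC)c3)c(OC)c2)c(OC)c1
F6 | step 15 | dimer FG bromide, 5-bromo-1,3-dimethoxy-2-(3,4,5-trimethoxyphenoxy)benzene | COc1cc(Br)cc(OC)c1Oc1cc(OC)c(OC)c(OC)c1
F7 | step 15 | dimer FG iodide, 5-iodo-1,3-dimethoxy-2-(3,4,5-trimethoxyphenoxy)benzene | COc1cc(I)cc(OC)c1Oc1cc(OC)c(OC)c(OC)c1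
F8 | step 7 | trimer ABC 1-bromovinyl ether, 2-{4-[4-(1-bromoethenoxy)-3,5-dimethoxyphenoxy]-3,5-dimethoxyphenoxy}-1,3,5-trimethoxybenzene | COc1cc(OC)c(Oc2cc(OC)c(Oc3cc(OC)c(OC(Br)=C)c(OC)c3)c(OC)c2)c(OC)c1
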